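**Retrosynthetic overview**

1. Feature: ring B (C5–C10) together with C4 is a ring-opened pinane. C8 (as carbonyl), C9 and the methyl-bearing C10 are the enone carbons of verbenone, C4 is its CMe2 bridge carbon, already bonded to C5, and the one bond in excess is C4–C7.
2. Target 28 ⇒ diol 27 ⇒ alkyne 24 (C13 methyl, C13=C14 and C15 by methylalumination/formaldehyde) ⇒ alcohol 20, whose C9 allyl group is C11–C13.
3. 20 ⇒ enedione 14: axial C2–OH from the C2 ketone, C8 methyl and C7=C8 from the C8 enol triflate, second C4 methyl by cuprate addition.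
4. 14 ⇒ keto acid 11 (key disconnection): a Lewis acid cleaves C4–C7 to leave an isopropenyl group on C5, and the C2 acylium on the C10 arm acylates its terminus, forming C2–C3.
5. 11 ⇒ (1S)-(−)-verbenone 1 + vinyl (C1, C2) + allyl bromide. Ring order: ring B from the chiral pool, ring A closed in step 7.

Key step: step 7

Remark: atom labels C1–C15 are the labdane positions of the target in every compound; it is assumed that (1S)-(−)-verbenone of high enantiomeric purity is used, since every stereocentre is relayed from it.

**Route**

Step 1
Reactants: 1 (1S)-(−)-verbenone; 2 vinylmagnesium bromide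
Product: 3 4,6,6-trimethyl-4-vinylbicyclo[3.1.1]heptan-2-one (vinyl anti to the CMe2 bridge)
Conditions: CuI (10 mol %), THF, −40 → 0 °C; then 1 M HCl
Reagents that add atoms: none
Why: Copper-catalysed conjugate addition of the Grignard reagent to the β,β-disubstituted enone; the vinyl group enters C10 from the face of the CH2 bridge because the inner methyl of the CMe2 bridge covers the other face, which sets the quaternary C10 and places C1 trans to C4 across the C10–C5 bond (the later trans ring fusion).

Step 2
Reactants: 3
Product: 5 4-(2-hydroxyethyl)-4,6,6-trimethylbicyclo[3.1.1]heptan-2-ol (both C8 carbinol epimers), via borane adduct 4 (not isolated)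
Conditions: BH3·THF (2.5 equiv), THF, 0 °C → rt; then NaOH, H2O2, 0 °C → rt
Reagents that add atoms: hydrogen peroxide, OO
Why: Anti-Markovnikov hydroboration–oxidation of the neopentyl vinyl group puts the hydroxyl on the terminal carbon (C2), and the accompanying reduction of the C8 ketone is harmless because both carbinol epimers are reoxidised in step 3.

Step 3
Reactants: 5
Product: 6 2-(2,6,6-trimethyl-4-oxobicyclo[3.1.1]heptan-2-yl)acetic acid (acid arm anti to the CMe2 bridge)
Conditions: CrO3, H2SO4, acetone/H2O, 0 °C
Reagents that add atoms: water, O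
Why: Jones oxidation takes the primary alcohol through the aldehyde hydrate to the carboxylic acid and the secondary alcohol back to the ketone, the pinanone cyclobutane being stable to cold dilute acid.

Step 4
Reactants: 6
Product: 7 methyl ester of 6
Conditions: MeI, K2CO3, DMF, rt
Reagents that add atoms: iodomethane, CI
Why: SN2 O-alkylation of the potassium carboxylate removes the acid proton so that one equivalent of base suffices for the ketone enolate in step 5.

Step 5
Reactants: 7; 8 allyl bromide
Product: 10 methyl 2-(3-allyl-2,6,6-trimethyl-4-oxobicyclo[3.1.1]heptan-2-yl)acetate (allyl anti to the CMe2 bridge), via lithium enolate 9 (not isolated)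
Conditions: LiN(i-Pr)2 (1.05 equiv), THF, −78 °C; then 8, DMPU, −78 → −20 °C
Reagents that add atoms: none
Why: Kinetic ketone enolate alkylation: C9 is the only α-carbon of the ketone that can enolise (the bridgehead C7 cannot, Bredt's rule) and is more acidic than the ester methylene, and allyl bromide approaches anti to the CMe2 bridge; the C9 configuration is provisional because it is reset in step 7.

Step 6
Reactants: 10
Product: 11 3-allyl-4-(carboxymethyl)-4,6,6-trimethylbicyclo[3.1.1]heptan-2-one
Conditions: LiOH, THF/MeOH/H2O, 40 °C; then 1 M HCl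
Reagents that add atoms: lithium hydroxide, [Li+].[OH-]
Why: Saponification of the methyl ester (acyl–oxygen cleavage) frees the carboxylic acid that serves as the acyl donor, while the hindered ketone and the cyclobutane are inert to hydroxide.

Step 7
Reactants: 11
Product: 14 trans-fused 9-allyl-4,10-dimethyl-3-ene-2,8-dione (equatorial C9 allyl), via mixed anhydride 12 (not isolated), via isopropenyl ketone 13 (not isolated)
Conditions: (CF3CO)2O (2.5 equiv), CH2Cl2, 0 °C; then BF3·OEt2 (3 equiv), 0 °C → rt; then K2CO3, MeOH, rt
Reagents that add atoms: none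
Why: Proposed new method: BF3 activation of the C8 carbonyl lets the strained C4–C7 bond ionise toward the tertiary C4 cation, which leaves C7=C8 as an enol derivative and loses a methyl proton to give the isopropenyl group on C5 (13); the mixed anhydride on the neighbouring C10 arm then ionises to the C2 acylium, which attacks the alkene terminus (the future C3) in a 6-endo-trig closure of ring A through the tertiary C4 cation, and loss of the C3 proton gives the conjugated enone. The closest known reactions are the BF3·OEt2/Zn(OAc)2/Ac2O opening of pinan-2-ones to 4-isopropenylcyclohexenyl acetates and the trifluoroacetic anhydride cyclisation of 5-methylhex-5-enoic acids to 3-methylcyclohex-2-enones; only their union in one flask is new. The step needs the acylium to choose the isopropenyl terminus over C7 of the C8 enol (which would give a bridged bicyclo[2.2.2]octane-2,6-dione) and over the allyl group: the isopropenyl carbon is 1,1-disubstituted and sits gauche to the acyl arm on the chair of ring B, whereas attack at C7 needs a boat with the arm as flagpole and an enol whose oxygen is tied up by BF3 or as its trifluoroacetate, and the monosubstituted allyl alkene would have to close a seven-membered ring through a secondary cation. Before the cleavage the acyl group has no partner, because the bridgehead C7 cannot enolise and C9 is too close. No bond at C5 or C10 is broken, so the trans ring fusion set in step 1 should be kept, and C9 is reset through the C8 enol in the basic work-up, where axial protonation anti to the C10 methyl and the equatorial preference of the allyl group both favour the epimer shown. A δ-lactone from capture of the C4 cation by the carboxyl group would re-ionise under the same conditions and drain to the enone.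

Step 8
Reactants: 14
Product: 15 C2 trimethylsilyl enol ether (C2=C3) of 9-allyl-4,4,10-trimethyl-trans-decalin-2,8-dione
Conditions: Me2CuLi (from MeLi and CuI, 2 equiv), Me3SiCl, THF, −78 → −40 °C; Et3N, pentane, cold aq. NaHCO3; used crude
Reagents that add atoms: methyllithium, [Li]C; chlorotrimethylsilane, C[Si](C)(C)Cl
Why: Silyl chloride-accelerated Gilman conjugate addition to the β,β-disubstituted enone builds the quaternary C4 (no new stereocentre) while the saturated C8 ketone reacts far more slowly at low temperature, and the enolate is trapped regiospecifically as the C2=C3 enol silane, which masks C2 during steps 9 and 10.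

Step 9
Reactants: 15
Product: 17 C8 enol triflate (C7=C8) of 15, via potassium enolate 16 (not isolated)
Conditions: KN(SiMe3)2, THF, −78 °C; then PhNTf2, −78 → 0 °C
Reagents that add atoms: N-phenylbis(trifluoromethanesulfonimide), O=S(=O)(N(c1ccccc1)S(=O)(=O)C(F)(F)F)C(F)(F)F
Why: Kinetic deprotonation of the only free ketone at the unhindered C7 methylene (not at the tertiary C9 beside the quaternary C10) and O-sulfonylation give the C7=C8 enol triflate with C9 untouched, the enol silane having no acidic proton toward the amide base.

Step 10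
Reactants: 17
Product: 19 9-allyl-4,4,8,10-tetramethyl-trans-octal-7-en-2-one, via enol silane 18 (not isolated)
Conditions: MeZnCl, Pd(PPh3)4 (5 mol %), THF, rt → 50 °C; then 1 M HCl, THF, 0 °C
Reagents that add atoms: methylzinc chloride, C[Zn]Cl
Why: Negishi cross-coupling of the alkenyl triflate installs the C8 methyl with the double bond fixed at C7=C8, and the acidic work-up hydrolyses the enol silane to the C2 ketone.

Step 11
Reactants: 19
Product: 20 9-allyl-4,4,8,10-tetramethyl-trans-octal-7-en-2-ol (axial 2-OH cis to the C10 methyl)
Conditions: LiBH(s-Bu)3, THF, −78 °C; then NaOH, H2O2, 0 °C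
Reagents that add atoms: none
Why: Bulky hydride reduction: the axial methyl groups on C4 and C10 block the axial trajectory at C2, so hydride arrives equatorially from the opposite face and the alcohol is formed axial, cis to the C10 methyl (2S).

Step 12
Reactants: 20
Product: 22 3-(2-hydroxy-octalinyl)propan-1-ol (C13 primary alcohol of 20), via B-alkyl-9-BBN 21 (not isolated)
Conditions: 9-BBN (2.5 equiv), THF, 0 °C → rt; then NaOH, H2O2
Reagents that add atoms: hydrogen peroxide, OO
Why: Hydroboration–oxidation with the hindered dialkylborane is selective for the monosubstituted allyl alkene over the trisubstituted C7=C8 alkene and places the hydroxyl on the terminal carbon C13.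

Step 13
Reactants: 22
Product: 23 C13 aldehyde with free axial 2-OH
Conditions: TEMPO (10 mol %), PhI(OAc)2, CH2Cl2, rt
Reagents that add atoms: none
Why: Oxoammonium (TEMPO) oxidation is selective for the primary alcohol over the hindered axial secondary alcohol and stops at the aldehyde.

Step 14
Reactants: 23
Product: 24 terminal alkyne (C13≡C14) with free axial 2-OH
Conditions: dimethyl (1-diazo-2-oxopropyl)phosphonate, K2CO3, MeOH, 0 °C → rt
Reagents that add atoms: dimethyl (1-diazo-2-oxopropyl)phosphonate, COP(=O)(OC)C(=[N+]=[N-])C(C)=O
Why: Seyferth–Gilbert homologation in the Ohira–Bestmann variant converts the aldehyde into the terminal alkyne under mild base that the free alcohol and the alkene tolerate.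

Step 15
Reactants: 24
Product: 27 (13E)-labda-7,13-diene-2,15-diol (2-OH axial), via alkenylalane 25 (not isolated), via lithium alanate 26 (not isolated)
Conditions: AlMe3 (4 equiv), Cp2ZrCl2 (0.25 equiv), CH2Cl2, 0 °C → rt; volatiles removed; n-BuLi, THF, −78 °C; (CH2O)n, −78 °C → rt; then aq. potassium sodium tartrate
Reagents that add atoms: trimethylaluminium, C[Al](C)C; paraformaldehyde (as formaldehyde), C=O
Why: Negishi zirconium-catalysed methylalumination adds methyl and aluminium syn across the terminal alkyne with the methyl on C13, and the alanate attacks formaldehyde with retention at C14, which gives the (13E) allylic alcohol, the C2 hydroxyl being carried as its aluminium alkoxide.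

Step 16
Reactants: 27
Product: 28 target diacetate CNP0314870.1
Conditions: Ac2O, pyridine, DMAP (cat.), CH2Cl2, rt → 40 °C
Reagents that add atoms: acetic anhydride, CC(=O)OC(C)=O
Why: DMAP-catalysed acylation esterifies both the primary allylic and the hindered axial secondary alcohol without touching the alkenes or any stereocentre.

**Compound list**

1 | (1S)-(−)-verbenone, (1S,5S)-4,6,6-trimethylbicyclo[3.1.1]hept-3-en-2-one | CC1=CC(=O)[C@H]2C[C@@H]1C2(C)C | starting material
2 | vinylmagnesium bromide | C=C[Mg]Br | starting material
3 | 4,6,6-trimethyl-4-vinylbicyclo[3.1.1]heptan-2-one, vinyl anti to the CMe2 bridge, bridgeheads as in 1 | C=C[C@@]1(C)CC(=O)[C@H]2C[C@@H]1C2(C)C | intermediate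
4 | borane adduct of 3 (C2 alkylborane and C8 alkoxyborane, drawn as monomeric BH2 groups) | BCC[C@@]1(C)CC(OB)[C@H]2C[C@@H]1C2(C)C | intermediate
5 | 4-(2-hydroxyethyl)-4,6,6-trimethylbicyclo[3.1.1]heptan-2-ol, carbinol centre C8 as epimer mixture (left open in the SMILES) | OCC[C@@]1(C)CC(O)[C@H]2C[C@@H]1C2(C)C | intermediate
6 | 2-(2,6,6-trimethyl-4-oxobicyclo[3.1.1]heptan-2-yl)acetic acid, acid arm anti to the CMe2 bridge | OC(=O)C[C@@]1(C)CC(=O)[C@H]2C[C@@H]1C2(C)C | intermediate
7 | methyl ester of 6 | COC(=O)C[C@@]1(C)CC(=O)[C@H]2C[C@@H]1C2(C)C | intermediate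
8 | allyl bromide | C=CCBr | starting material
9 | lithium enolate of 7 (C8–OLi, C8=C9) | COC(=O)C[C@@]1(C)C=C(O[Li])[C@H]2C[C@@H]1C2(C)C | intermediate
10 | methyl 2-(3-allyl-2,6,6-trimethyl-4-oxobicyclo[3.1.1]heptan-2-yl)acetate, allyl anti to the CMe2 bridge | COC(=O)C[C@@]1(C)[C@@H](CC=C)C(=O)[C@H]2C[C@@H]1C2(C)C | intermediate
11 | 3-allyl-4-(carboxymethyl)-4,6,6-trimethylbicyclo[3.1.1]heptan-2-one, carboxymethyl and allyl anti to the CMe2 bridge (key-step precursor) | OC(=O)C[C@@]1(C)[C@@H](CC=C)C(=O)[C@H]2C[C@@H]1C2(C)C | intermediate
12 | mixed trifluoroacetic anhydride of 11 | O=C(C[C@@]1(C)[C@@H](CC=C)C(=O)[C@H]2C[C@@H]1C2(C)C)OC(=O)C(F)(F)F | intermediate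
13 | ring-opened mixed anhydride: 2-allyl-1-methyl-3-oxo-6-isopropenylcyclohexyl acetic trifluoroacetic anhydride, isopropenyl trans to the acyl arm | O=C(C[C@@]1(C)[C@@H](CC=C)C(=O)CC[C@@H]1C(C)=C)OC(=O)C(F)(F)F | intermediate
14 | 9-allyl-4,10-dimethyl-trans-decal-3-ene-2,8-dione (labdane numbering; H5 trans to the C10 methyl, allyl equatorial and cis to the C10 methyl) | CC1=CC(=O)C[C@]2(C)[C@@H]1CCC(=O)[C@H]2CC=C | intermediate
15 | 9-allyl-4,4,10-trimethyl-2-(trimethylsilyloxy)-trans-octal-2-en-8-one (C2=C3 enol silane) | CC1(C)C=C(O[Si](C)(C)C)C[C@]2(C)[C@@H]1CCC(=O)[C@H]2CC=C | intermediate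
16 | potassium C7=C8 enolate of 15 | CC1(C)C=C(O[Si](C)(C)C)C[C@]2(C)[C@@H]1CC=C(O[K])[C@H]2CC=C | intermediate
17 | C7=C8 enol triflate of 15 | CC1(C)C=C(O[Si](C)(C)C)C[C@]2(C)[C@@H]1CC=C(OS(=O)(=O)C(F)(F)F)[C@H]2CC=C | intermediate
18 | 9-allyl-4,4,8,10-tetramethyl-2-(trimethylsilyloxy)-trans-hexahydronaphthalene-2,7-diene (enol silane of 19) | CC1(C)C=C(O[Si](C)(C)C)C[C@]2(C)[C@@H]1CC=C(C)[C@H]2CC=C | intermediate
19 | 9-allyl-4,4,8,10-tetramethyl-trans-octal-7-en-2-one | CC1(C)CC(=O)C[C@]2(C)[C@@H]1CC=C(C)[C@H]2CC=C | intermediate
20 | 9-allyl-4,4,8,10-tetramethyl-trans-octal-7-en-2-ol, 2-OH axial and cis to the C10 methyl | CC1(C)C[C@H](O)C[C@]2(C)[C@@H]1CC=C(C)[C@H]2CC=C | intermediate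
21 | B-(C13-alkyl)-9-borabicyclo[3.3.1]nonane adduct of 20 | CC1(C)C[C@H](O)C[C@]2(C)[C@@H]1CC=C(C)[C@H]2CCCB1C2CCCC1CCC2 | intermediate
22 | C13 primary alcohol (2,13-diol) | CC1(C)C[C@H](O)C[C@]2(C)[C@@H]1CC=C(C)[C@H]2CCCO | intermediate
23 | C13 aldehyde with free 2-OH | CC1(C)C[C@H](O)C[C@]2(C)[C@@H]1CC=C(C)[C@H]2CCC=O | intermediate
24 | C13≡C14 terminal alkyne with free 2-OH | CC1(C)C[C@H](O)C[C@]2(C)[C@@H]1CC=C(C)[C@H]2CCC#C | intermediate
25 | (E)-alkenyldimethylalane (Al on C14, methyl on C13), 2-O-dimethylaluminium alkoxide | CC1(C)C[C@H](O[Al](C)C)C[C@]2(C)[C@@H]1CC=C(C)[C@H]2CC/C(C)=C/[Al](C)C | intermediate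
26 | lithium butyl(alkenyl)dimethylalanate of 25 | CC1(C)C[C@H](O[Al](C)C)C[C@]2(C)[C@@H]1CC=C(C)[C@H]2CC/C(C)=C/[Al-](C)(C)CCCC.[Li+] | intermediate
27 | (13E)-labda-7,13-diene-2,15-diol, 2-OH axial | CC1(C)C[C@H](O)C[C@]2(C)[C@@H]1CC=C(C)[C@H]2CC/C(C)=C/CO | intermediate
28 | (2S,5R,9R,10R,13E)-labda-7,13-diene-2,15-diyl diacetate (ent-labdane; 2-OAc axial, cis to the C10 methyl) | CC1(C)C[C@H](OC(C)=O)C[C@]2(C)[C@@H]1CC=C(C)[C@H]2CC/C(C)=C/COC(C)=O | target

**Step count and risks**

Total steps: 16. Longest linear sequence: 16 steps (1 → 28).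

Steps most likely to fail:

1. Step 7 (proposed new method). What may go wrong:
   - the acylium may be intercepted by the C7 enol carbon or by the allyl alkene instead of the isopropenyl terminus;
   - the C4 cation may be trapped as a lactone that does not re-ionise;
   - C5 may epimerise by dienol formation, or C9 may equilibrate incompletely.

   Fallback with known chemistry, from 10 back to 14: the two events are separated. Ester 10, which carries no acyl donor, is opened with BF3·OEt2/Zn(OAc)2/Ac2O at rt (the established pinan-2-one cleavage) to the ring-opened enol acetate ester F1. LiOH in aqueous THF then cleaves both the enol acetate and the methyl ester to the isopropenyl keto acid F2. F2 is cyclised with (CF3CO)2O in CH2Cl2 at 0 °C without a Lewis acid (known mixed-anhydride acylation of a 1,1-disubstituted alkene, under which the ketone is not enolised), followed by K2CO3/MeOH, to give 14.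

2. Step 8. What may go wrong: attack of the cuprate at C4 (a quaternary centre beside the ring fusion, syn-axial to the C10 methyl) may be too slow, so that addition to the C8 carbonyl or loss of the labile enol silane on handling takes over.

   Fallback, from 14 back to 19: the order of events is reversed so that no ketone or enol silane has to survive. KN(SiMe3)2/PhNTf2 at −78 °C on 14 should deprotonate the unhindered C7 methylene of the saturated ketone in preference to the neopentyl C1 methylene of the enone, giving the C8 enol triflate enone F3. Pd(PPh3)4/MeZnCl gives the 8-methyl-7-ene enone F4. With no ketone left, the methyl is forced onto C4 with MeMgBr, CuBr·SMe2 (cat.), Me3SiCl and HMPA in THF, which gives enol silane 18, and 1 M HCl returns to 19.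

3. Step 15. What may go wrong: the aluminium alkoxide at C2 may slow or divert the zirconium-catalysed methylalumination, or the alanate may capture formaldehyde incompletely.

   Fallback, from 24 back to 27: carbometalation is replaced by directed hydroalumination. n-BuLi (2.2 equiv) and (CH2O)n convert 24 into the propargylic diol F5. NaAlH2(OCH2CH2OMe)2 in THF followed by I2 at −78 °C gives, by alkoxide-directed trans-hydroalumination, the (Z)-3-iodoallylic diol F6. Me2CuLi in Et2O at 0 °C replaces iodine by methyl with retention to give 27.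

**Further compounds**

F1 | step 7 | methyl 2-(4-acetoxy-2-allyl-1-methyl-6-isopropenylcyclohex-3-enyl)acetate (C7=C8 enol acetate, isopropenyl trans to the ester arm) | COC(=O)C[C@@]1(C)[C@@H](CC=C)C(OC(C)=O)=CC[C@@H]1C(C)=C
F2 | step 7 | 2-(2-allyl-1-methyl-3-oxo-6-isopropenylcyclohexyl)acetic acid, C9 as epimer mixture (left open) | OC(=O)C[C@@]1(C)C(CC=C)C(=O)CC[C@@H]1C(C)=C
F3 | step 8 | C7=C8 enol triflate of 14 (enone intact) | CC1=CC(=O)C[C@]2(C)[C@@H]1CC=C(OS(=O)(=O)C(F)(F)F)[C@H]2CC=C
F4 | step 8 | 9-allyl-4,8,10-trimethyl-trans-hexahydronaphthalene-3,7-dien-2-one | CC1=CC(=O)C[C@]2(C)[C@@H]1CC=C(C)[C@H]2CC=C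
F5 | step 15 | propargylic diol (C13≡C14–C15H2OH, free 2-OH) | CC1(C)C[C@H](O)C[C@]2(C)[C@@H]1CC=C(C)[C@H]2CCC#CCO
F6 | step 15 | (13Z)-13-iodo allylic diol (iodine on C13, cis to C15) | CC1(C)C[C@H](O)C[C@]2(C)[C@@H]1CC=C(C)[C@H]2CC/C(I)=C/CO
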